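## Analysis of the target

The target is a 6/10/5 tricycle. Cyclohexenone ring A (C1, C10–C14) shares the C1–C10 bond with ten-membered ring B (C1–C10), and ring B carries the α-methylbutenolide ring C (C7, C8, C17, C19, O) across C7–C8. There are five stereocentres: quaternary C1 (R, C15 methyl), C2 (S, propionate), C7 (R, lactone oxygen), C10 (R) and C14 (S, acetate). H-10 and the C15 methyl are trans, so ring B leaves ring A through two trans-disposed bonds (C1–C2 and C10–C9). The C14 acetate is anti to the C15 methyl, and C7 is remote from the other four centres. C7–H is γ to the lactone carbonyl and doubly allylic, so base can epimerise it or trigger elimination to an alkylidene butenolide; the α-acetoxy enone and the two esters rule out strong bases and nucleophiles late on, and the (Z)-C5=C6 alkene must keep its geometry. The hard parts are the ten-membered carbocycle containing a trisubstituted (Z)-alkene and a tetrasubstituted alkene, and the contiguous C14–C1(–C2)–C10 array around a quaternary carbon. The strategy rests on the tetrasubstituted C8=C17 alkene of ring C: its four substituents (C9, the oxygen-bearing C7, the C18 methyl and the C19 carboxyl) correspond one-to-one to an anti addition of a C9 nucleophile and CO2 across a C8≡C17 propargylic alcohol.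

## Retrosynthetic reasoning

36 ⇒ 35. The C14–O bond is cut first. An α-acetoxy ketone would not survive the organometallic, carbanion and hydride steps. In enone 35 the only α′ position is C14, because C1 is quaternary. The forward step must deliver acetate anti to the axial C15 methyl.

35 ⇒ 34 ⇒ 33 ⇒ 32 ⇒ 31. The enone is traced back to a C13 silyl ether, because a free enone would be attacked by the Grignard reagent of the key step and by the sulfone anion. The propionate is traced to ketone 31; its quaternary neighbour C1 and methylene neighbour C3 differ enough in size for a reagent-controlled reduction.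

31 ⇒ 30 ⇒ 29. Ring B is opened at C3–C4. This is the one ring bond that joins a carbon acidified by the C2 carbonyl (C3) to an allylic electrophile (C4), and it lies far from C7. Ring A on one side and the butenolide–(Z)-alkene unit on the other hold the two ends, and a sulfonyl group at C3 lowers the pKa so that carbonate suffices. The forward reaction must give C-alkylation under high dilution without touching C7–H, followed by reductive desulfonylation.

29 ⇒ 28 ⇒ 27 ⇒ 26 ⇒ 25 ⇒ 24. These are functional group changes. The β-keto sulfone is made from the C2 aldehyde by a Lewis-acid diazo homologation, so no carbanion meets the butenolide. The allylic bromide is made last. The three silyl ethers of 24 are graded (C2 triethylsilyl, C4 primary allylic TBS, C13 hindered secondary TBS) so that each is released in turn.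

24 ⇒ 20 + 18 + 19. This is the key disconnection: C8–C9, C17–C19 and O–C19 are cut together. Ring C is taken apart to Grignard reagent 20 (ring A with C9 as the nucleophile), alkynol 18 (C4–C8, C17, C18, with C7 already set) and carbon dioxide 19, through intermediates 21–23. Cutting here makes the tetrasubstituted alkene regio- and stereospecifically and joins two fragments of similar size.

20 ⇒ 12 ⇒ 11 ⇒ 10 ⇒ 9 ⇒ 8. The C9 bromide and the C2 silyl ether come from trans-diol 9, and both hydroxymethyl carbons come from the lactone acetal of 8. The forward steps must distinguish the neopentyl C2 hydroxyl from the less hindered C9 hydroxyl.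

8 ⇒ 7 ⇒ 6 ⇒ 5. Ring A is opened at C11=C12 (ring-closing metathesis), and the C13 oxygen is the carbonyl of enone 6. This leaves a five-membered lactone carrying all of C1, C2, C9 and C10.

5 ⇒ 4 ⇒ 3 ⇒ 2 ⇒ 1. C1–C14, C1–C15 and C10–C11 are cut. On the lactone of 1 each new group enters anti to its neighbour: the isopropenyl group anti to the menthyloxy group, then the C14 arm anti to the isopropenyl group. This fixes C10 and the quaternary C1 with the trans C9/C2 relationship. A six-membered-ring enolate next to a quaternary carbon bearing two groups of similar size would not give this control.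

18 ⇒ 17 ⇒ 15 + 16 ⇒ 14 ⇒ 13. C7–C8 is cut (Grignard reagent 16 on a Weinreb amide). The (Z)-C5=C6 geometry is taken from the ring of butenolide 13, and C7 is set by asymmetric reduction of ynone 17.

## Alternatives that were turned down

Alternative 1: The disconnection is C9–C10 and C1–C2, both on ring A, joined in one flask from enone A2, furylmethyl Grignard reagent A3 and aldehyde A4 to give A1. In the forward key step A3 adds to C10 of A2 under CuBr·SMe2 catalysis, the enolate is transmetalated with Cp2ZrCl2 and adds through C1 to A4; no ring closes.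
- In favour: two hindered bonds and three stereocentres (C10, C1, C2) are made at once, and the anti relationship of the two new groups gives the trans C9/C2 pattern directly. On this point it is stronger than the chosen route, which needs several steps for the same centres.
- Against: A1 has ring A with the ketone at C14 and C11–C13 saturated, so the C13 carbonyl, the C11=C12 alkene and the C14 acetate must all be installed later on a congested ring. The aldol of a tetrasubstituted enolate is reversible, and its C2 facial control is hard to guarantee. Ring B still has to be closed, with C7 created during that closure, and the furan still has to be oxidised to the butenolide.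
- Comparison: the chosen strategy offers instead a butenolide delivered complete, with C7 preset and ring A already at the right oxidation pattern.

Alternative 2: The disconnection is C14–C1 and O–C2, which builds ring A last on a preformed ring B/ring C diene; oxime A6 gives A5. In the forward key step the dipole generated from A6 with NaOCl adds across the (Z)-C1=C2 alkene, closing ring A and a temporary isoxazoline.
- In favour: the quaternary C1 and the C2 oxygen are set together and stereospecifically from the alkene geometry, and the isoxazoline masks a β-hydroxy ketone. For C1/C2 this is as strong as the chosen route or stronger.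
- Against: the ten-membered (Z,Z)-diene with the butenolide must be closed first, without ring A to pre-organise it. The facial selectivity of the cycloaddition depends on a medium-ring conformation that cannot be predicted with confidence. After N–O cleavage the carbonyl sits at C14, not C13, so further redox steps follow. The oxidant also meets the electron-rich C5=C6 alkene and the butenolide.
- Comparison: the chosen strategy closes ring B between two rigid ends (ring A and ring C) and keeps the oxidation pattern of ring A fixed from the fragment stage.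

Alternative 3: The disconnection is C1–C2, by [2,3]-Wittig–Still ring contraction of thirteen-membered α-stannyl allylic ether A8 to A7. In the forward key step tin–lithium exchange at C2 with n-BuLi triggers the shift that forms C1–C2, breaks O–C13 and contracts the ring to ring B.
- In favour: a thirteen-membered ether is easier to close than a ten-membered carbocycle, and the configuration of the C13 oxygen is transferred suprafacially to the quaternary C1 while the C2 carbinol is formed. For the C1–C2 bond this is stronger than the chosen route.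
- Against: the C13 oxygen is consumed and A7 has a C13=C14 alkene and a saturated C11, so ring A must be re-oxidised at three positions. n-BuLi forces ring C to be carried as an open bis-silyl ether, so the butenolide is built afterwards. [1,2]-Shift and transannular pathways compete, and the configuration of the stannyl carbon must be controlled.
- Comparison: the chosen strategy offers fewer redox corrections after its key step and a butenolide that is formed once and never re-opened.

Key step: step 16

Remarks on the chemistry: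
- Atom numbers are those of the target: C15 is the methyl on C1, C16 that on C5, C18 that on C17, C20 that on C11.
- "Menthyl" means (1R,2S,5R)-2-isopropyl-5-methylcyclohexyl.
- Assumption: C13 is drawn as the 13R epimer expected from step 6; its configuration is erased in step 27, so the other epimer would serve equally.
- Assumption: C3 of 30 forms as a mixture of epimers, which converge in step 23.

## Route

Step 1
Reactants: 1 (5R)-5-(menthyloxy)furan-2(5H)-one
Product: 2 (4S,5R)-5-(menthyloxy)-4-(prop-1-en-2-yl)dihydrofuran-2(3H)-one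
Conditions: CH2=C(Me)MgBr, CuBr·SMe2 (10 mol %), THF, −78 → −40 °C; aq NH4Cl
Reagents that add atoms: isopropenylmagnesium bromide, CC(=C)[Mg]Br
Why: Copper-catalysed conjugate addition to a γ-alkoxybutenolide; the menthyloxy group on C9 shields one face, so the isopropenyl group (C11, C20) enters trans to it and sets C10.

Step 2
Reactants: 2 (4S,5R)-5-(menthyloxy)-4-(prop-1-en-2-yl)dihydrofuran-2(3H)-one
Product: 3 (3R,4S,5R)-3-methyl-5-(menthyloxy)-4-(prop-1-en-2-yl)dihydrofuran-2(3H)-one
Conditions: LiN(i-Pr)2, THF, −78 °C; MeI, −78 → −40 °C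
Reagents that add atoms: iodomethane, CI
Why: Lactone enolate alkylation installs C15, expected anti to the isopropenyl group; the configuration at C1 is not critical because C1 is enolised again in step 3.

Step 3
Reactants: 3 (3R,4S,5R)-3-methyl-5-(menthyloxy)-4-(prop-1-en-2-yl)dihydrofuran-2(3H)-one
Product: 4 N-methoxy-N-methyl-2-[(3R,4R,5R)-3-methyl-5-(menthyloxy)-2-oxo-4-(prop-1-en-2-yl)tetrahydrofuran-3-yl]acetamide
Conditions: LiN(i-Pr)2, THF–DMPU, −78 °C; BrCH2C(O)N(OMe)Me, −78 → −20 °C
Reagents that add atoms: 2-bromo-N-methoxy-N-methylacetamide, BrCC(=O)N(C)OC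
Why: Second enolate alkylation; the electrophile (C14, C13) approaches the planar enolate anti to the C10 isopropenyl group, so the C14 arm is trans to C11 and the C15 methyl cis to it, which sets the quaternary C1.

Step 4
Reactants: 4 N-methoxy-N-methyl-2-[(3R,4R,5R)-3-methyl-5-(menthyloxy)-2-oxo-4-(prop-1-en-2-yl)tetrahydrofuran-3-yl]acetamide
Product: 5 (3R,4R,5R)-3-methyl-5-(menthyloxy)-3-(2-oxobut-3-en-1-yl)-4-(prop-1-en-2-yl)dihydrofuran-2(3H)-one
Conditions: CH2=CHMgBr, THF, −78 → 0 °C; cold aq NaHSO4
Reagents that add atoms: vinylmagnesium bromide, C=C[Mg]Br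
Why: Weinreb ketone synthesis; the chelated tetrahedral adduct prevents over-addition, and the α-quaternary lactone carbonyl is too hindered to compete; the cold acidic quench keeps the released amine from adding to the vinyl ketone.

Step 5
Reactants: 5 (3R,4R,5R)-3-methyl-5-(menthyloxy)-3-(2-oxobut-3-en-1-yl)-4-(prop-1-en-2-yl)dihydrofuran-2(3H)-one
Product: 6 (3R,3aR,7aR)-3-(menthyloxy)-4,7a-dimethyl-3a,7-dihydroisobenzofuran-1,6(3H,7aH)-dione
Conditions: second-generation Hoveyda–Grubbs catalyst (5 mol %), toluene, 80 °C
Reagents that add atoms: none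
Why: Ring-closing metathesis of the vinyl ketone with the isopropenyl group forms C11=C12 and closes ring A as a 3-methylcyclohexenone; the trans ring fusion is already fixed by C1 and C10.

Step 6
Reactants: 6 (3R,3aR,7aR)-3-(menthyloxy)-4,7a-dimethyl-3a,7-dihydroisobenzofuran-1,6(3H,7aH)-dione
Product: 7 (3R,3aR,6R,7aR)-6-hydroxy-3-(menthyloxy)-4,7a-dimethyl-3a,6,7,7a-tetrahydroisobenzofuran-1(3H)-one
Conditions: LiBH(s-Bu)3, THF, −78 °C
Reagents that add atoms: none
Why: 1,2-Reduction of a β,β-disubstituted enone; the bulky hydride should approach anti to the axial C15 methyl and give the C13 alcohol cis to C15, while the lactone is untouched at this temperature.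

Step 7
Reactants: 7 (3R,3aR,6R,7aR)-6-hydroxy-3-(menthyloxy)-4,7a-dimethyl-3a,6,7,7a-tetrahydroisobenzofuran-1(3H)-one
Product: 8 (3R,3aR,6R,7aR)-6-(tert-butyldimethylsilyloxy)-3-(menthyloxy)-4,7a-dimethyl-3a,6,7,7a-tetrahydroisobenzofuran-1(3H)-one
Conditions: TBSOTf, 2,6-lutidine, CH2Cl2, −78 → 0 °C
Reagents that add atoms: tert-butyldimethylsilyl trifluoromethanesulfonate, CC(C)(C)[Si](C)(C)OS(=O)(=O)C(F)(F)F
Why: Silyl triflate silylation of a hindered secondary allylic alcohol; the resulting hindered TBS ether is the most robust of the three silyl ethers used and is removed only in step 26.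

Step 8
Reactants: 8 (3R,3aR,6R,7aR)-6-(tert-butyldimethylsilyloxy)-3-(menthyloxy)-4,7a-dimethyl-3a,6,7,7a-tetrahydroisobenzofuran-1(3H)-one
Product: 9 [(1R,2R,5R)-5-(tert-butyldimethylsilyloxy)-1,3-dimethylcyclohex-3-ene-1,2-diyl]dimethanol
Conditions: LiAlH4, THF, 0 → 20 °C
Reagents that add atoms: none
Why: Hydride reduction of the lactone carbonyl (C2) and, after collapse of the ring-opened hemiacetal, of the C9 aldehyde gives the trans diol and releases menthol; the silyl ether is stable to LiAlH4.

Step 9
Reactants: 9 [(1R,2R,5R)-5-(tert-butyldimethylsilyloxy)-1,3-dimethylcyclohex-3-ene-1,2-diyl]dimethanol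
Product: 10 [(1R,4R,6R)-4-(tert-butyldimethylsilyloxy)-6-(hydroxymethyl)-2,6-dimethylcyclohex-2-en-1-yl]methyl 2,4,6-triisopropylbenzenesulfonate
Conditions: 2,4,6-(i-Pr)3C6H2SO2Cl, pyridine, CH2Cl2, −20 → 0 °C
Reagents that add atoms: 2,4,6-triisopropylbenzenesulfonyl chloride, CC(C)c1cc(C(C)C)c(S(Cl)(=O)=O)c(C(C)C)c1
Why: Selective sulfonylation; the bulky arenesulfonyl chloride should prefer the C9 hydroxyl over the neopentyl C2 hydroxyl next to the quaternary carbon, and the low temperature keeps the hydroxy sulfonate from closing to a cyclic ether.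

Step 10
Reactants: 10 [(1R,4R,6R)-4-(tert-butyldimethylsilyloxy)-6-(hydroxymethyl)-2,6-dimethylcyclohex-2-en-1-yl]methyl 2,4,6-triisopropylbenzenesulfonate
Product: 11 [(1R,4R,6R)-4-(tert-butyldimethylsilyloxy)-2,6-dimethyl-6-[(triethylsilyloxy)methyl]cyclohex-2-en-1-yl]methyl 2,4,6-triisopropylbenzenesulfonate
Conditions: TESOTf, 2,6-lutidine, CH2Cl2, −78 °C
Reagents that add atoms: triethylsilyl trifluoromethanesulfonate, CC[Si](CC)(CC)OS(=O)(=O)C(F)(F)F
Why: Silyl triflate silylation of the neopentyl C2 hydroxyl; the triethylsilyl ether is the most acid-labile of the three silyl ethers and can be removed first, in step 17.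

Step 11
Reactants: 11 [(1R,4R,6R)-4-(tert-butyldimethylsilyloxy)-2,6-dimethyl-6-[(triethylsilyloxy)methyl]cyclohex-2-en-1-yl]methyl 2,4,6-triisopropylbenzenesulfonate
Product: 12 tert-butyl({(1R,4R,5R)-4-(bromomethyl)-3,5-dimethyl-5-[(triethylsilyloxy)methyl]cyclohex-2-en-1-yl}oxy)dimethylsilane
Conditions: LiBr, DMF, 60 °C
Reagents that add atoms: lithium bromide, [Li+].[Br-]
Why: SN2 displacement of the primary sulfonate at C9; the silyl ether oxygen at C2 is a poor neighbouring group, so cyclic ether formation should not compete.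

Step 12
Reactants: 13 4-methylfuran-2(5H)-one
Product: 14 (Z)-4-hydroxy-N-methoxy-N,3-dimethylbut-2-enamide
Conditions: MeONHMe·HCl, AlMe3, CH2Cl2, 0 → 20 °C
Reagents that add atoms: N,O-dimethylhydroxylamine hydrochloride, CNOC.Cl
Why: Weinreb aminolysis opens the lactone at the acyl carbon; the (Z)-geometry of C5=C6 is inherited from the ring, and the β-methyl group disfavours conjugate addition of the aluminium amide.

Step 13
Reactants: 14 (Z)-4-hydroxy-N-methoxy-N,3-dimethylbut-2-enamide
Product: 15 (Z)-4-(tert-butyldimethylsilyloxy)-N-methoxy-N,3-dimethylbut-2-enamide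
Conditions: TBSCl, imidazole, DMF, 0 °C
Reagents that add atoms: tert-butyl(chloro)dimethylsilane, CC(C)(C)[Si](C)(C)Cl
Why: Standard silylation of the primary allylic C4 hydroxyl, done at once so that the (Z)-hydroxy amide cannot relactonise.

Step 14
Reactants: 15 (Z)-4-(tert-butyldimethylsilyloxy)-N-methoxy-N,3-dimethylbut-2-enamide; 16 prop-1-ynylmagnesium bromide
Product: 17 (Z)-7-(tert-butyldimethylsilyloxy)-6-methylhept-5-en-2-yn-4-one
Conditions: THF, −78 → 0 °C; inverse quench into cold aq NaHSO4
Reagents that add atoms: none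
Why: Weinreb ketone synthesis forms C7–C8; the chelated adduct stops at the ketone, and the cold acidic quench prevents addition of the released amine to the ynone.

Step 15
Reactants: 17 (Z)-7-(tert-butyldimethylsilyloxy)-6-methylhept-5-en-2-yn-4-one
Product: 18 (R,Z)-7-(tert-butyldimethylsilyloxy)-6-methylhept-5-en-2-yn-4-ol
Conditions: (R)-2-methyl-CBS-oxazaborolidine (20 mol %), catecholborane, toluene, −78 °C
Reagents that add atoms: none
Why: Corey–Bakshi–Shibata reduction; the branched (Z)-alkenyl group should act as the large substituent and the linear propynyl group as the small one, so the (R)-catalyst is expected to give the 7R alcohol; catecholborane at low temperature avoids hydroboration.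

Step 16
Reactants: 12 tert-butyl({(1R,4R,5R)-4-(bromomethyl)-3,5-dimethyl-5-[(triethylsilyloxy)methyl]cyclohex-2-en-1-yl}oxy)dimethylsilane; 18 (R,Z)-7-(tert-butyldimethylsilyloxy)-6-methylhept-5-en-2-yn-4-ol; 19 carbon dioxide
Product: 24 ring A–butenolide conjugate (C2 OTES; C4 OTBS; C13 OTBS), via Grignard reagent 20 (not isolated), via chloromagnesium alkoxide 21 (not isolated), via alkenylmagnesium chelate 22 (not isolated), via hydroxy acid 23 (not isolated)
Conditions: 12, Mg, THF, 40 °C; 18 (1.5 equiv), MeMgCl (1.5 equiv), THF, 0 °C; combine, CuI (10 mol %), THF–toluene, 20 → 45 °C; CO2 (1 atm), −20 → 20 °C; 1 M HCl to pH 3, 0 °C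
Reagents that add atoms: none
Why: This is a copper-catalysed anti-carbomagnesiation of a propargylic alcohol with a CO2 quench, the known route from alkyl Grignard reagents and magnesium propargyl alkoxides to butenolides, applied here to a β-branched primary alkyl group. Alkoxide 21 is made first so that none of 20 is spent on the hydroxyl, and CuI carries the C9 alkyl group from 20 to the alkyne. The alkoxide anchors magnesium on oxygen, so carbon is delivered to the proximal carbon C8 (forming C8–C9) and magnesium ends anti at C17 in the five-membered chelate 22. CO2 inserts into the C17–Mg bond with retention (forming C17–C19), which places the carboxylate cis to the C7 oxygen. Acidification gives hydroxy acid 23, which closes ring C by 5-exo-trig attack of the C7 hydroxyl on the C19 carboxyl carbon. No stereocentre is formed; C7 is carried as its alkoxide and is never deprotonated at carbon, and the C8=C17 geometry follows from the anti addition. The step needs regioselectivity (C9 to C8, not C17) and anti stereoselectivity, both secured by the alkoxide chelate, and chemoselectivity for the alkyne over the C5=C6 and C11=C12 alkenes, which no neighbouring alkoxide activates.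

Step 17
Reactants: 24 ring A–butenolide conjugate (C2 OTES; C4 OTBS; C13 OTBS)
Product: 25 primary alcohol (24 with the C2 hydroxyl free)
Conditions: PPTS (cat.), MeOH–CH2Cl2, 0 °C
Reagents that add atoms: none
Why: Acid-catalysed methanolysis removes the triethylsilyl ether, which is far more labile than the primary allylic and hindered secondary TBS ethers.

Step 18
Reactants: 25 primary alcohol (24 with the C2 hydroxyl free)
Product: 26 C2 aldehyde
Conditions: Dess–Martin periodinane, CH2Cl2, 0 → 20 °C
Reagents that add atoms: none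
Why: Dess–Martin oxidation under neutral conditions; the aldehyde has no α-hydrogen (C1 is quaternary), so it cannot epimerise.

Step 19
Reactants: 26 C2 aldehyde
Product: 27 β-keto sulfone (C2 ketone, C3 phenylsulfonylmethylene)
Conditions: PhSO2CHN2, SnCl2 (10 mol %), CH2Cl2, 20 °C
Reagents that add atoms: (diazomethylsulfonyl)benzene, [N-]=[N+]=CS(=O)(=O)c1ccccc1
Why: Roskamp homologation; the diazo carbon adds to the SnCl2-activated aldehyde and a 1,2-hydride shift with loss of N2 gives the β-keto sulfone directly, installing C3 with no base and no carbanion near C7–H.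

Step 20
Reactants: 27 β-keto sulfone (C2 ketone, C3 phenylsulfonylmethylene)
Product: 28 allylic alcohol (27 with the C4 hydroxyl free)
Conditions: HF·pyridine, pyridine, THF, 0 °C
Reagents that add atoms: none
Why: Buffered fluoride cleaves the unhindered primary allylic TBS ether at C4 much faster than the hindered secondary TBS ether at C13.

Step 21
Reactants: 28 allylic alcohol (27 with the C4 hydroxyl free)
Product: 29 allylic bromide (C4 bromide)
Conditions: CBr4, PPh3, CH2Cl2, −20 °C
Reagents that add atoms: carbon tetrabromide, BrC(Br)(Br)Br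
Why: Appel bromination under neutral conditions; direct SN2 at the primary carbon keeps the (Z)-C5=C6 geometry.

Step 22
Reactants: 29 allylic bromide (C4 bromide)
Product: 30 tricyclic keto sulfone (rings A, B and C; C2 ketone, C3 sulfone, C13 OTBS)
Conditions: Cs2CO3, MeCN, 0.002 M by syringe-pump addition, 40 °C
Reagents that add atoms: none
Why: Intramolecular C-alkylation of the β-keto sulfone anion by the allylic bromide forms C3–C4 and closes ring B; carbonate is strong enough for the keto sulfone (several pK units more acidic than C7–H) and high dilution suppresses oligomers; C3 forms as an epimer mixture.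

Step 23
Reactants: 30 tricyclic keto sulfone (rings A, B and C; C2 ketone, C3 sulfone, C13 OTBS)
Product: 31 tricyclic C2 ketone
Conditions: SmI2, THF–MeOH, −78 °C
Reagents that add atoms: none
Why: Reductive desulfonylation of an α-sulfonyl ketone by electron transfer; at −78 °C without polar additives the butenolide and the ketone should not be reduced.

Step 24
Reactants: 31 tricyclic C2 ketone
Product: 32 (2S)-alcohol
Conditions: (R)-2-methyl-CBS-oxazaborolidine, catecholborane, toluene, −40 °C
Reagents that add atoms: none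
Why: Corey–Bakshi–Shibata reduction under reagent control; the quaternary C1 is the large group and the C3 methylene the small one, so the (R)-catalyst should deliver hydride to give the 2S carbinol without relying on the ring B conformation.

Step 25
Reactants: 32 (2S)-alcohol
Product: 33 C2 propionate
Conditions: (EtCO)2O, DMAP, pyridine, CH2Cl2, 20 °C
Reagents that add atoms: propionic anhydride, CCC(=O)OC(=O)CC
Why: DMAP-catalysed acylation of a hindered secondary alcohol; pyridine is too weak a base to deprotonate C7–H.

Step 26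
Reactants: 33 C2 propionate
Product: 34 C13 allylic alcohol
Conditions: HF·pyridine, THF, 20 → 40 °C
Reagents that add atoms: none
Why: Acidic fluoride removes the remaining hindered TBS ether; both esters and the butenolide tolerate these non-basic conditions.

Step 27
Reactants: 34 C13 allylic alcohol
Product: 35 ring A enone (C13 ketone)
Conditions: Dess–Martin periodinane, CH2Cl2, 0 °C
Reagents that add atoms: none
Why: Neutral oxidation of the allylic alcohol gives the C11=C12–C13=O enone and erases the C13 stereocentre.

Step 28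
Reactants: 35 ring A enone (C13 ketone)
Product: 36 target (C14 acetate)
Conditions: Mn(OAc)3·2H2O, benzene, reflux (Dean–Stark)
Reagents that add atoms: manganese triacetate, CC(=O)[O-].CC(=O)[O-].CC(=O)[O-].[Mn+3]
Why: α′-Acetoxylation of an enone through its manganese enolate; C14 is the only α′ position (C1 is quaternary), and acetate should be delivered axially, anti to the axial C15 methyl, which gives 14S.

## Compound list

1 | (5R)-5-(menthyloxy)furan-2(5H)-one | O=C1C=C[C@H](O[C@@H]2C[C@H](C)CC[C@H]2C(C)C)O1 | starting material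
2 | (4S,5R)-5-(menthyloxy)-4-(prop-1-en-2-yl)dihydrofuran-2(3H)-one | CC(=C)[C@@H]1CC(=O)O[C@H]1O[C@@H]2C[C@H](C)CC[C@H]2C(C)C | intermediate
3 | (3R,4S,5R)-3-methyl-5-(menthyloxy)-4-(prop-1-en-2-yl)dihydrofuran-2(3H)-one | CC(=C)[C@@H]1[C@@H](C)C(=O)O[C@H]1O[C@@H]2C[C@H](C)CC[C@H]2C(C)C | intermediate
4 | N-methoxy-N-methyl-2-[(3R,4R,5R)-3-methyl-5-(menthyloxy)-2-oxo-4-(prop-1-en-2-yl)tetrahydrofuran-3-yl]acetamide | CC(=C)[C@@H]1[C@@](C)(CC(=O)N(C)OC)C(=O)O[C@H]1O[C@@H]2C[C@H](C)CC[C@H]2C(C)C | intermediate
5 | (3R,4R,5R)-3-methyl-5-(menthyloxy)-3-(2-oxobut-3-en-1-yl)-4-(prop-1-en-2-yl)dihydrofuran-2(3H)-one | CC(=C)[C@@H]1[C@@](C)(CC(=O)C=C)C(=O)O[C@H]1O[C@@H]2C[C@H](C)CC[C@H]2C(C)C | intermediate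
6 | (3R,3aR,7aR)-3-(menthyloxy)-4,7a-dimethyl-3a,7-dihydroisobenzofuran-1,6(3H,7aH)-dione (trans-fused ring A enone lactone acetal) | O=C1C=C(C)[C@H]2[C@H](O[C@@H]3C[C@H](C)CC[C@H]3C(C)C)OC(=O)[C@]2(C)C1 | intermediate
7 | (3R,3aR,6R,7aR)-6-hydroxy-3-(menthyloxy)-4,7a-dimethyl-3a,6,7,7a-tetrahydroisobenzofuran-1(3H)-one | O[C@H]1C=C(C)[C@H]2[C@H](O[C@@H]3C[C@H](C)CC[C@H]3C(C)C)OC(=O)[C@]2(C)C1 | intermediate
8 | (3R,3aR,6R,7aR)-6-(tert-butyldimethylsilyloxy)-3-(menthyloxy)-4,7a-dimethyl-3a,6,7,7a-tetrahydroisobenzofuran-1(3H)-one | CC(C)(C)[Si](C)(C)O[C@H]1C=C(C)[C@H]2[C@H](O[C@@H]3C[C@H](C)CC[C@H]3C(C)C)OC(=O)[C@]2(C)C1 | intermediate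
9 | [(1R,2R,5R)-5-(tert-butyldimethylsilyloxy)-1,3-dimethylcyclohex-3-ene-1,2-diyl]dimethanol | CC(C)(C)[Si](C)(C)O[C@H]1C=C(C)[C@@H](CO)[C@](C)(CO)C1 | intermediate
10 | [(1R,4R,6R)-4-(tert-butyldimethylsilyloxy)-6-(hydroxymethyl)-2,6-dimethylcyclohex-2-en-1-yl]methyl 2,4,6-triisopropylbenzenesulfonate | CC(C)(C)[Si](C)(C)O[C@H]1C=C(C)[C@@H](COS(=O)(=O)c2c(C(C)C)cc(C(C)C)cc2C(C)C)[C@](C)(CO)C1 | intermediate
11 | [(1R,4R,6R)-4-(tert-butyldimethylsilyloxy)-2,6-dimethyl-6-[(triethylsilyloxy)methyl]cyclohex-2-en-1-yl]methyl 2,4,6-triisopropylbenzenesulfonate | CC(C)(C)[Si](C)(C)O[C@H]1C=C(C)[C@@H](COS(=O)(=O)c2c(C(C)C)cc(C(C)C)cc2C(C)C)[C@](C)(CO[Si](CC)(CC)CC)C1 | intermediate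
12 | tert-butyl({(1R,4R,5R)-4-(bromomethyl)-3,5-dimethyl-5-[(triethylsilyloxy)methyl]cyclohex-2-en-1-yl}oxy)dimethylsilane (ring A bromide) | CC(C)(C)[Si](C)(C)O[C@H]1C=C(C)[C@@H](CBr)[C@](C)(CO[Si](CC)(CC)CC)C1 | intermediate
13 | 4-methylfuran-2(5H)-one | CC1=CC(=O)OC1 | starting material
14 | (Z)-4-hydroxy-N-methoxy-N,3-dimethylbut-2-enamide | CON(C)C(=O)/C=C(/C)CO | intermediate
15 | (Z)-4-(tert-butyldimethylsilyloxy)-N-methoxy-N,3-dimethylbut-2-enamide | CON(C)C(=O)/C=C(/C)CO[Si](C)(C)C(C)(C)C | intermediate
16 | prop-1-ynylmagnesium bromide | CC#C[Mg]Br | starting material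
17 | (Z)-7-(tert-butyldimethylsilyloxy)-6-methylhept-5-en-2-yn-4-one | CC#CC(=O)/C=C(/C)CO[Si](C)(C)C(C)(C)C | intermediate
18 | (R,Z)-7-(tert-butyldimethylsilyloxy)-6-methylhept-5-en-2-yn-4-ol | CC#C[C@H](O)/C=C(/C)CO[Si](C)(C)C(C)(C)C | intermediate
19 | carbon dioxide | O=C=O | starting material
20 | {[(1R,4R,6R)-4-(tert-butyldimethylsilyloxy)-2,6-dimethyl-6-[(triethylsilyloxy)methyl]cyclohex-2-en-1-yl]methyl}magnesium bromide (ring A Grignard reagent, C9–Mg) | CC(C)(C)[Si](C)(C)O[C@H]1C=C(C)[C@@H](C[Mg]Br)[C@](C)(CO[Si](CC)(CC)CC)C1 | intermediate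
21 | chloromagnesium alkoxide of 18 | CC#C[C@H](O[Mg]Cl)/C=C(/C)CO[Si](C)(C)C(C)(C)C | intermediate
22 | alkenylmagnesium chelate (five-membered ring Mg–O–C7–C8=C17; C9 on C8, anti to Mg) | CC1=C(C[C@@H]2C(C)=C[C@H](O[Si](C)(C)C(C)(C)C)C[C@@]2(C)CO[Si](CC)(CC)CC)[C@@H](/C=C(/C)CO[Si](C)(C)C(C)(C)C)O[Mg]1 | intermediate
23 | (Z)-γ-hydroxy acid (C19 carboxyl on C17 cis to the C7 carbinol; 7R) | OC(=O)/C(C)=C(/C[C@@H]1C(C)=C[C@H](O[Si](C)(C)C(C)(C)C)C[C@@]1(C)CO[Si](CC)(CC)CC)[C@H](O)/C=C(/C)CO[Si](C)(C)C(C)(C)C | intermediate
24 | (5R)-5-[(1Z)-3-(tert-butyldimethylsilyloxy)-2-methylprop-1-en-1-yl]-4-{[(1R,4R,6R)-4-(tert-butyldimethylsilyloxy)-2,6-dimethyl-6-[(triethylsilyloxy)methyl]cyclohex-2-en-1-yl]methyl}-3-methylfuran-2(5H)-one | CC(C)(C)[Si](C)(C)OC/C(C)=C\[C@H]1OC(=O)C(C)=C1C[C@@H]1C(C)=C[C@H](O[Si](C)(C)C(C)(C)C)C[C@@]1(C)CO[Si](CC)(CC)CC | intermediate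
25 | compound 24 with the C2 hydroxyl free (1R,7R,10R,13R; 5Z) | CC(C)(C)[Si](C)(C)OC/C(C)=C\[C@H]1OC(=O)C(C)=C1C[C@@H]1C(C)=C[C@H](O[Si](C)(C)C(C)(C)C)C[C@@]1(C)CO | intermediate
26 | C2 aldehyde of 25 (1R,7R,10R,13R; 5Z) | CC(C)(C)[Si](C)(C)OC/C(C)=C\[C@H]1OC(=O)C(C)=C1C[C@@H]1C(C)=C[C@H](O[Si](C)(C)C(C)(C)C)C[C@@]1(C)C=O | intermediate
27 | β-keto sulfone: C2 ketone, C3 CH2SO2Ph, C4 OTBS, C13 OTBS (1R,7R,10R,13R; 5Z) | CC(C)(C)[Si](C)(C)OC/C(C)=C\[C@H]1OC(=O)C(C)=C1C[C@@H]1C(C)=C[C@H](O[Si](C)(C)C(C)(C)C)C[C@@]1(C)C(=O)CS(=O)(=O)c1ccccc1 | intermediate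
28 | β-keto sulfone with the C4 hydroxyl free | OC/C(C)=C\[C@H]1OC(=O)C(C)=C1C[C@@H]1C(C)=C[C@H](O[Si](C)(C)C(C)(C)C)C[C@@]1(C)C(=O)CS(=O)(=O)c1ccccc1 | intermediate
29 | β-keto sulfone with the C4 allylic bromide | BrC/C(C)=C\[C@H]1OC(=O)C(C)=C1C[C@@H]1C(C)=C[C@H](O[Si](C)(C)C(C)(C)C)C[C@@]1(C)C(=O)CS(=O)(=O)c1ccccc1 | intermediate
30 | tricyclic keto sulfone: rings A, B and C, C2 ketone, C3 SO2Ph (both epimers), C13 OTBS (1R,7R,10R,13R; 5Z) | O=C1C(S(=O)(=O)c3ccccc3)C/C(C)=C\[C@H]2OC(=O)C(C)=C2C[C@@H]2C(C)=C[C@H](O[Si](C)(C)C(C)(C)C)C[C@@]12C | intermediate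
31 | tricyclic C2 ketone, C13 OTBS (1R,7R,10R,13R; 5Z) | O=C1CC/C(C)=C\[C@H]2OC(=O)C(C)=C2C[C@@H]2C(C)=C[C@H](O[Si](C)(C)C(C)(C)C)C[C@@]12C | intermediate
32 | tricyclic (2S)-alcohol, C13 OTBS (1R,2S,7R,10R,13R; 5Z) | O[C@H]1CC/C(C)=C\[C@H]2OC(=O)C(C)=C2C[C@@H]2C(C)=C[C@H](O[Si](C)(C)C(C)(C)C)C[C@@]12C | intermediate
33 | tricyclic C2 propionate, C13 OTBS (1R,2S,7R,10R,13R; 5Z) | CCC(=O)O[C@H]1CC/C(C)=C\[C@H]2OC(=O)C(C)=C2C[C@@H]2C(C)=C[C@H](O[Si](C)(C)C(C)(C)C)C[C@@]12C | intermediate
34 | tricyclic C2 propionate, C13 alcohol (1R,2S,7R,10R,13R; 5Z) | CCC(=O)O[C@H]1CC/C(C)=C\[C@H]2OC(=O)C(C)=C2C[C@@H]2C(C)=C[C@H](O)C[C@@]12C | intermediate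
35 | tricyclic C2 propionate, ring A enone (C13 ketone, C14 methylene) (1R,2S,7R,10R; 5Z) | CCC(=O)O[C@H]1CC/C(C)=C\[C@H]2OC(=O)C(C)=C2C[C@@H]2C(C)=CC(=O)C[C@@]12C | intermediate
36 | CNP0109273.3: tricyclic butenolide with C2 propionate, C13 ketone, C14 acetate (1R,2S,7R,10R,14S; 5Z) | CCC(=O)O[C@H]1CC/C(C)=C\[C@H]2OC(=O)C(C)=C2C[C@@H]2C(C)=CC(=O)[C@@H](OC(C)=O)[C@@]12C | target

## Step count and least certain steps

Total: 28 steps. Longest linear sequence: 24 steps (steps 1–11 and 16–28); the alkynol branch (steps 12–15) is 4 steps.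

Step 16 (key step).
- Most likely failure: slow or incomplete carbomagnesiation, because the C9 alkyl group is β-branched and flanked by a quaternary carbon, so transfer from magnesium to copper and on to the alkyne is hindered. Reduction of the alkyne by β-hydride transfer, Wurtz coupling during magnesium insertion and protonation of the Grignard reagent would then compete.
- Fallback: a stoichiometric organocopper syn-addition to a γ-hydroxy ynoate, which is known chemistry. It sets out from 12 and 15. Amide 15 is treated with LiC≡CCO2Et to give ethyl (Z)-7-(tert-butyldimethylsilyloxy)-6-methyl-4-oxohept-5-en-2-ynoate F1. Reduction with the (R)-CBS catalyst and catecholborane gives ethyl (R,Z)-7-(tert-butyldimethylsilyloxy)-4-hydroxy-6-methylhept-5-en-2-ynoate F2. Bromide 12 is converted to 20 and then, with CuBr·SMe2 (1 equiv), to the organocopper reagent RCu. RCu adds syn across the ynoate of F2 (hydroxyl first deprotonated with MeMgCl) at −78 °C, with C9 going to C8. The α-metallated enoate is methylated at C17 with MeI/DMPU. Acidic work-up lactonises the ester onto the C7 hydroxyl, and the route rejoins at 24.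

Step 22.
- Most likely failure: oligomerisation by intermolecular alkylation, because ten-membered rings close slowly. Deprotonation at C7 would lead to epimerisation or 1,4-elimination of HBr, and O-alkylation of the enolate is also possible.
- Fallback: a Tsuji–Trost macrocyclisation under neutral conditions. It sets out from 28, which with methyl chloroformate and pyridine gives the allylic methyl carbonate F3. Zerovalent palladium (Pd(PPh3)4, dppe, THF, 60 °C, high dilution) ionises the carbonate, and the keto sulfone attacks the less hindered C4 terminus, rejoining the route at 30.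

Step 19.
- Most likely failure: slow addition of the diazo sulfone to the neopentyl aldehyde, with alkyl migration or epoxide formation competing with the hydride shift.
- Fallback: carbanion addition followed by oxidation. It sets out from 26; PhSO2CH2Li premixed with CeCl3 (a weakly basic organocerium reagent) at −78 °C gives the β-hydroxy sulfone F4, and Dess–Martin oxidation rejoins the route at 27.

Step 28.
- Most likely failure: poor site selectivity (oxidation at the γ positions C10 or C20 through the extended enol, or radical attack on C5=C6), and erosion of the C14 configuration by enolisation at reflux.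
- Fallback: a Rubottom sequence. It sets out from 35; LiN(SiMe3)2 with TMSCl as internal quench at −78 °C gives the cross-conjugated silyl dienol ether F5. Epoxidation with dimethyldioxirane at −78 °C and mild acid give the α′-hydroxy enone F6, and acetylation (Ac2O, DMAP) rejoins the route at 36. This fallback accepts a brief exposure of C7–H to a hindered base at low temperature.

Step 15.
- Most likely failure: low enantioselectivity, because the catalyst must tell an alkenyl from an alkynyl group, together with some conjugate reduction.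
- Fallback: kinetic resolution. It sets out from 17; NaBH4/CeCl3 gives the racemic alcohol F7, and lipase-catalysed acylation with vinyl acetate is expected to convert the (S)-enantiomer into acetate F8 and leave the (R)-alcohol, rejoining the route at 18.

Step 9.
- Most likely failure: insufficient discrimination between the two hindered primary hydroxyls, and closure of the hydroxy sulfonate to a cyclic ether.
- Fallback: selective deprotection in place of selective activation. It sets out from 9; TESOTf gives the bis(triethylsilyl) ether F9. Methanolysis with PPTS at −20 °C should cleave the less hindered C9 silyl ether to give the C9 alcohol F10, which has C2 already protected. Appel bromination (CBr4, PPh3) rejoins the route at 12.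

## Further compounds

F1 | step 16 | ethyl (Z)-7-(tert-butyldimethylsilyloxy)-6-methyl-4-oxohept-5-en-2-ynoate | CCOC(=O)C#CC(=O)/C=C(/C)CO[Si](C)(C)C(C)(C)C
F2 | step 16 | ethyl (R,Z)-7-(tert-butyldimethylsilyloxy)-4-hydroxy-6-methylhept-5-en-2-ynoate | CCOC(=O)C#C[C@H](O)/C=C(/C)CO[Si](C)(C)C(C)(C)C
F3 | step 22 | allylic methyl carbonate of 28 (C4 OCO2Me) | COC(=O)OC/C(C)=C\[C@H]1OC(=O)C(C)=C1C[C@@H]1C(C)=C[C@H](O[Si](C)(C)C(C)(C)C)C[C@@]1(C)C(=O)CS(=O)(=O)c1ccccc1
F4 | step 19 | β-hydroxy sulfone (C2 carbinol, both epimers; C3 CH2SO2Ph) | CC(C)(C)[Si](C)(C)OC/C(C)=C\[C@H]1OC(=O)C(C)=C1C[C@@H]1C(C)=C[C@H](O[Si](C)(C)C(C)(C)C)C[C@@]1(C)C(O)CS(=O)(=O)c1ccccc1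
F5 | step 28 | silyl dienol ether of 35 (C13 OSiMe3, C13=C14, C11=C12) | CCC(=O)O[C@H]1CC/C(C)=C\[C@H]2OC(=O)C(C)=C2C[C@@H]2C(C)=CC(O[Si](C)(C)C)=C[C@@]12C
F6 | step 28 | (14S)-α′-hydroxy enone (C14 hydroxyl in place of the acetate of 36) | CCC(=O)O[C@H]1CC/C(C)=C\[C@H]2OC(=O)C(C)=C2C[C@@H]2C(C)=CC(=O)[C@@H](O)[C@@]12C
F7 | step 15 | racemic (Z)-7-(tert-butyldimethylsilyloxy)-6-methylhept-5-en-2-yn-4-ol | CC#CC(O)/C=C(/C)CO[Si](C)(C)C(C)(C)C
F8 | step 15 | (S,Z)-7-(tert-butyldimethylsilyloxy)-6-methylhept-5-en-2-yn-4-yl acetate | CC#C[C@@H](OC(C)=O)/C=C(/C)CO[Si](C)(C)C(C)(C)C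
F9 | step 9 | bis(triethylsilyl) ether of diol 9 | CC(C)(C)[Si](C)(C)O[C@H]1C=C(C)[C@@H](CO[Si](CC)(CC)CC)[C@](C)(CO[Si](CC)(CC)CC)C1
F10 | step 9 | [(1R,4R,6R)-4-(tert-butyldimethylsilyloxy)-2,6-dimethyl-6-[(triethylsilyloxy)methyl]cyclohex-2-en-1-yl]methanol | CC(C)(C)[Si](C)(C)O[C@H]1C=C(C)[C@@H](CO)[C@](C)(CO[Si](CC)(CC)CC)C1
A1 | alternative 1 | ring A aldol adduct (C14 ketone, C2 alcohol, silylfuran as masked ring C, C6 vinyl iodide) | O[C@@H](CC/C(C)=C\I)[C@@]1(C)[C@H](Cc2coc([Si](C)(C)C)c2C)[C@@H](C)CCC1=O
A2 | alternative 1 | (S)-2,4-dimethylcyclohex-2-en-1-one | O=C1CC[C@H](C)C=C1C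
A3 | alternative 1 | {[4-methyl-5-(trimethylsilyl)furan-3-yl]methyl}magnesium bromide | Br[Mg]Cc1coc([Si](C)(C)C)c1C
A4 | alternative 1 | (Z)-5-iodo-4-methylpent-4-enal | O=CCC/C(C)=C\I
A5 | alternative 2 | isoxazoline-bridged tetracycle (rings A, B and C plus isoxazoline; C13 OTBS) | O1[C@H]2CC/C(C)=C\[C@H]3OC(=O)C(C)=C3C[C@@H]3C(C)=C[C@@H](O[Si](C)(C)C(C)(C)C)C(=N1)[C@@]23C
A6 | alternative 2 | ring B/ring C (1Z,5Z)-diene with the C11–C14 side chain on C10 ending in the C14 aldoxime (C13 OTBS) | C/C1=C/CC/C(C)=C\[C@H]2OC(=O)C(C)=C2C[C@@H]1/C(C)=C\[C@@H](O[Si](C)(C)C(C)(C)C)/C=N/O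
A7 | alternative 3 | ring A/ring B bicyclic C2 alcohol with C13=C14 alkene (C7 OTBS, open ring C) | O[C@H]1CC/C(C)=C\[C@@H](O[Si](C)(C)C(C)(C)C)/C(=C(/C)CO[Si](C)(C)C(C)(C)C)C[C@@H]2[C@@H](C)CC=C[C@@]12C
A8 | alternative 3 | thirteen-membered α-(tributylstannyl) allylic ether (O bridging C2 and C13; C1=C14 alkene) | CCCC[Sn](CCCC)(CCCC)[C@H]1CC/C(C)=C\[C@@H](O[Si](C)(C)C(C)(C)C)/C(=C(/C)CO[Si](C)(C)C(C)(C)C)C[C@@H]2[C@@H](C)C[C@@H](O1)C=C2C
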